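**Plan**
- Retrosynthesis: the O–CH3 bond of a methyl-protected phenol is cut first, then the C4'–Br bond of ring B (electrophilic bromination), then the O–C1' and C2'–Br bonds of ring B together, leading back to a ring A phenoxide, benzyne and CBr4.
- Feature used: ring B carries the ether oxygen at C1' and a bromine on the adjacent C2', the 1,2-pattern left when ArO(−) and Br(+) add across an aryne triple bond. Its other bromine (C4') lies para to that oxygen, where bromination of an aryl ether enters, so the symmetrical parent benzyne suffices and the aryne step cannot give regioisomers (4-bromobenzyne would be attacked at both ends).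
- Forward, steps 1–3: the ring A phenol, 3,5,6-tribromo-2-methoxyphenol, is made from 2-bromo-6-methoxyphenol by mesylation, methoxy-directed dibromination and mesylate hydrolysis.
- Forward, steps 4–6: the two rings are joined by the aryne aryloxy-bromination, C4' is brominated and the methyl ether is cleaved; both benzene rings are bought, none is built.
- Stereochemistry: the target has no stereocentre and nothing stereochemical to set.

Key step: step 4

Remark: ring A locants follow 2-methoxyphenol numbering (C1 bears the oxygen that is arylated, C2 the methoxy group) and ring B locants are primed (C1' bears the ether oxygen); compounds 1, 7 and 8 are taken as commercially available.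

Step 1
Reactants: 1 2-bromo-6-methoxyphenol
Product: 2 2-bromo-6-methoxyphenyl methanesulfonate
Conditions: MsCl (1.2 equiv), Et3N (1.5 equiv), CH2Cl2, 0 °C to rt
Reagents that add atoms: methanesulfonyl chloride, CS(=O)(=O)Cl
Why: O-sulfonylation of a phenol with MsCl and an amine base is routine, and the mesylate, unlike an ester, should withstand Br2 and FeBr3 and switch off the ortho/para activation by this oxygen.

Step 2
Reactants: 2 2-bromo-6-methoxyphenyl methanesulfonate
Product: 4 3,5,6-tribromo-2-methoxyphenyl methanesulfonate, via 5,6-dibromo mesylate 3 (not isolated)
Conditions: Br2 (2.3 equiv), FeBr3 (5 mol %), CH2Cl2, 0 °C to 40 °C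
Reagents that add atoms: bromine, BrBr
Why: Lewis acid catalysed electrophilic aromatic bromination in which the methoxy group is the only donor, so bromine should enter para (C5) and then ortho (C3) to it, both carbons also being ortho or para to the C6 bromine, while C4 is meta to the methoxy group, para to the deactivating sulfonate and finally flanked by two bromines.

Step 3
Reactants: 4 3,5,6-tribromo-2-methoxyphenyl methanesulfonate
Product: 6 3,5,6-tribromo-2-methoxyphenol, via sodium phenoxide 5 (not isolated)
Conditions: NaOH (3 equiv), dioxane/H2O, 80 °C; then aq HCl
Reagents that add atoms: none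
Why: Alkaline hydrolysis of an aryl methanesulfonate, in which hydroxide cleaves the S–O bond (the tribromophenoxide is a good leaving group) to leave the sodium phenoxide while the aryl bromides and the methyl ether are inert to aqueous NaOH, and acidification frees the phenol.

Step 4
Reactants: 6 3,5,6-tribromo-2-methoxyphenol; 7 2-(trimethylsilyl)phenyl trifluoromethanesulfonate; 8 tetrabromomethane
Product: 12 1,2,5-tribromo-3-(2-bromophenoxy)-4-methoxybenzene, via potassium phenoxide 9 (not isolated), via benzyne 10 (not isolated), via arylpotassium 11 (not isolated)
Conditions: KH (1.0 equiv), THF, 0 °C; then CBr4 (3 equiv), KF (3 equiv), 18-crown-6 (3 equiv), slow addition of 7 (1.5 equiv), THF, 0 °C to rt; H2O quench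
Reagents that add atoms: none
Why: Proposed new method: KH first converts phenol 6 into potassium phenoxide 9 so that no O–H proton remains, fluoride then attacks silicon of 7 and triflate leaves to give benzyne 10, the phenoxide oxygen adds to the strained triple bond (O–C1') and the resulting ortho aryl anion 11 attacks a bromine of CBr4 in a halophilic substitution (C2'–Br) with tribromomethanide as leaving group. The closest known reaction types are the fluoride-induced aryne O-arylation of phenols, in which the same anion is merely protonated, aryne three-component couplings and sigma-bond insertions in which the aryl anion is captured by a halogen donor, and the bromination of aryllithiums by CBr4. No ring is closed and no stereocentre is formed. The step needs capture of the anion by bromine instead of a proton, which the aprotic medium (THF, pre-formed phenoxide, dried KF) and the excess of strongly bromophilic CBr4 should secure, and it needs the phenoxide to attack the aryne and not CBr4, which its three bromines and its para carbon wedged between two bromines make likely because they lower both its halophilicity and its tendency to C-bromination. Site selectivity across the triple bond does not arise because benzyne is symmetrical, which is the reason the C4' bromine is introduced only in step 5.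

Step 5
Reactants: 12 1,2,5-tribromo-3-(2-bromophenoxy)-4-methoxybenzene
Product: 13 1,2,5-tribromo-3-(2,4-dibromophenoxy)-4-methoxybenzene
Conditions: Br2 (1.05 equiv), FeBr3 (5 mol %), CH2Cl2, 0 °C to rt
Reagents that add atoms: bromine, BrBr
Why: Electrophilic aromatic bromination in which the ether oxygen conjugates mainly with the less hindered, less brominated ring B and directs bromine to its open para carbon C4' (as 2-bromoanisole gives 2,4-dibromoanisole), whereas C6' is screened by ring A, the only C–H of ring A, although para to the ether oxygen, lies between two bromines on a ring carrying three of them, and every position activated by the methoxy group is occupied.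

Step 6
Reactants: 13 1,2,5-tribromo-3-(2,4-dibromophenoxy)-4-methoxybenzene
Product: 15 3,4,6-tribromo-2-(2,4-dibromophenoxy)phenol, via aryloxydibromoborane 14 (not isolated)
Conditions: BBr3 (3 equiv), CH2Cl2, −78 °C to rt; then H2O
Reagents that add atoms: none
Why: Lewis acid cleavage of an aryl methyl ether, in which BBr3 coordinates the methoxy oxygen and bromide removes the methyl group by SN2 to give the aryloxydibromoborane that water hydrolyses, while the diaryl ether and the five C–Br bonds are untouched, as is usual for methoxylated polybrominated diphenyl ethers.

**Compound list**
1 | 2-bromo-6-methoxyphenol | COc1cccc(Br)c1O | starting material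
2 | 2-bromo-6-methoxyphenyl methanesulfonate | COc1cccc(Br)c1OS(C)(=O)=O | intermediate
3 | 5,6-dibromo-2-methoxyphenyl methanesulfonate | COc1ccc(Br)c(Br)c1OS(C)(=O)=O | intermediate
4 | 3,5,6-tribromo-2-methoxyphenyl methanesulfonate | COc1c(Br)cc(Br)c(Br)c1OS(C)(=O)=O | intermediate
5 | sodium 3,5,6-tribromo-2-methoxyphenoxide | COc1c(Br)cc(Br)c(Br)c1[O-].[Na+] | intermediate
6 | 3,5,6-tribromo-2-methoxyphenol | COc1c(Br)cc(Br)c(Br)c1O | intermediate
7 | 2-(trimethylsilyl)phenyl trifluoromethanesulfonate | C[Si](C)(C)c1ccccc1OS(=O)(=O)C(F)(F)F | starting material
8 | tetrabromomethane | BrC(Br)(Br)Br | starting material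
9 | potassium 3,5,6-tribromo-2-methoxyphenoxide | COc1c(Br)cc(Br)c(Br)c1[O-].[K+] | intermediate
10 | benzyne | C1#CC=CC=C1 | intermediate
11 | [2-(2,3,5-tribromo-6-methoxyphenoxy)phenyl]potassium | COc1c(Br)cc(Br)c(Br)c1Oc1ccccc1[K] | intermediate
12 | 1,2,5-tribromo-3-(2-bromophenoxy)-4-methoxybenzene | COc1c(Br)cc(Br)c(Br)c1Oc1ccccc1Br | intermediate
13 | 1,2,5-tribromo-3-(2,4-dibromophenoxy)-4-methoxybenzene | COc1c(Br)cc(Br)c(Br)c1Oc1ccc(Br)cc1Br | intermediate
14 | dibromo[3,4,6-tribromo-2-(2,4-dibromophenoxy)phenoxy]borane | BrB(Br)Oc1c(Br)cc(Br)c(Br)c1Oc1ccc(Br)cc1Br | intermediate
15 | 3,4,6-tribromo-2-(2,4-dibromophenoxy)phenol | Oc1c(Br)cc(Br)c(Br)c1Oc1ccc(Br)cc1Br | target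

**Step count**
Total steps: 6. Longest linear sequence: 6 steps (1 to 15; 7 and 8 are bought).

**Steps most likely to fail**

Step 4 (proposed new method). The aryl anion may be protonated before bromine transfer, so that the C2' bromine is lost. Benzyne may also be consumed by fluoride, bromide or tribromomethanide, or the phenoxide may attack CBr4 and be brominated on carbon. The fallback uses known chemistry, sets out from phenol 6 and comes back to the route at 13. Phenol 6 would be O-arylated with bis(2,4-dibromophenyl)iodonium chloride F1, itself prepared from 1,3-dibromobenzene and iodyl sulfate in concentrated H2SO4 followed by precipitation with NaCl. Heating the sodium salt of 6 with F1 (NaOH, H2O/dioxane, 80–100 °C) should transfer the 2,4-dibromophenyl group to oxygen by ligand coupling at iodine, a reaction well established for brominated phenols and brominated diaryliodonium salts. This gives 13 directly, so steps 4 and 5 are both replaced and only the demethylation remains.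

Step 2. The bromination may stall after the first bromine, bromine may enter C4, or the Lewis acid may erode the methyl ether. The fallback sets out from mesylate 2 and comes back at 4, and it replaces control by the methoxy group with control by a free hydroxyl. BBr3 in CH2Cl2 would cleave the methyl ether of 2 to 2-bromo-6-hydroxyphenyl methanesulfonate F2. Br2 (2 equiv) in AcOH at room temperature should then enter ortho and para to the free hydroxyl, the same two carbons C3 and C5, to give 3,5,6-tribromo-2-hydroxyphenyl methanesulfonate F3. O-Methylation of F3 with Me3SiCHN2 in MeOH/toluene, chosen to avoid a phenoxide that could take over the sulfonyl group from the neighbouring oxygen, leads back to 4.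

Step 5. Over-bromination at C6', attack on ring A or Lewis acid promoted migration of bromine may occur. The fallback sets out from 12 and comes back at 13, and it replaces direct bromination by a para-selective C–H thianthrenation. Treatment of 12 with thianthrene S-oxide, (CF3CO)2O and HBF4·OEt2 in MeCN (0 °C to rt) should give 5-[3-bromo-4-(2,3,5-tribromo-6-methoxyphenoxy)phenyl]thianthren-5-ium tetrafluoroborate F4, the sulfonium group entering para to the ether oxygen of ring B with the high site selectivity typical of this reaction. Copper-mediated photoredox bromination of F4 (LiBr, [Cu(MeCN)4]BF4, [Ru(bpy)3](PF6)2, MeCN, blue light) should then exchange the sulfonium group for bromine and give 13.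

**Further compounds**
F1 | step 4 | bis(2,4-dibromophenyl)iodonium chloride | Brc1ccc([I+]c2ccc(Br)cc2Br)c(Br)c1.[Cl-]
F2 | step 2 | 2-bromo-6-hydroxyphenyl methanesulfonate | Oc1cccc(Br)c1OS(C)(=O)=O
F3 | step 2 | 3,5,6-tribromo-2-hydroxyphenyl methanesulfonate | Oc1c(Br)cc(Br)c(Br)c1OS(C)(=O)=O
F4 | step 5 | 5-[3-bromo-4-(2,3,5-tribromo-6-methoxyphenoxy)phenyl]thianthren-5-ium tetrafluoroborate | COc1c(Br)cc(Br)c(Br)c1Oc1ccc([S+]2c3ccccc3Sc3ccccc32)cc1Br.F[B-](F)(F)F
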